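**Retrosynthetic overview**
- Last bond: the prenyl group is put on the only free carbon of ring B of the fully deprotected dimer.
- Before that: one Lewis-acid operation removes three benzyl ethers on ring B and the two methyl ethers ortho to the acetyl group on ring A.
- Key disconnection: the bridge CH2–ring A bond. The ring B aldehyde is used as its N–H hydrazone, a traceless benzyl-carbanion equivalent (carbonyl carbon with reversed polarity), and is coupled with the ring A aryl bromide under nickel catalysis, which gives the CH2 bridge directly.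
- Ring A bromide comes from 2,4,6-trimethoxytoluene (acetylation, bromination); ring B aldehyde comes from phloroacetophenone (benzylation, formylation).
- No ring is built: both benzene rings are bought, elaborated separately (ring A, then ring B) and joined in step 5.

Assumption: the target has no stereocentre and no stereogenic double bond, so there is no enantiomer to select; the structure is made as drawn.

**Route**

Step 1
Reactants: 1 2,4,6-trimethoxytoluene
Product: 2 1-(2,4,6-trimethoxy-3-methylphenyl)ethan-1-one
Conditions: Ac2O (1.1 equiv), Sc(OTf)3 (5 mol %), MeNO2, 50 °C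
Reagents that add atoms: acetic anhydride, CC(=O)OC(C)=O
Why: Friedel–Crafts acylation of a very electron-rich arene whose two free positions are equivalent; the Lewis acid is only catalytic, so no methyl ether is cleaved, and no stereocentre is formed.

Step 2
Reactants: 2 1-(2,4,6-trimethoxy-3-methylphenyl)ethan-1-one
Product: 3 1-(3-bromo-2,4,6-trimethoxy-5-methylphenyl)ethan-1-one
Conditions: NBS (1.05 equiv), MeCN, 0 °C → rt, dark
Reagents that add atoms: N-bromosuccinimide, O=C1CCC(=O)N1Br
Why: electrophilic aromatic bromination at the single free ring position, which is ortho, ortho and para to three methoxy groups and therefore reacts much faster than the ketone or the aryl methyl group.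

Step 3
Reactants: 4 1-(2,4,6-trihydroxyphenyl)ethan-1-one (phloroacetophenone)
Product: 5 1-[2,4,6-tris(benzyloxy)phenyl]ethan-1-one
Conditions: BnBr (3.6 equiv), K2CO3 (4 equiv), DMF, 70 °C
Reagents that add atoms: benzyl bromide, BrCc1ccccc1
Why: Williamson etherification (phenoxide O-alkylation) with excess base in DMF alkylates all three phenols, including those hydrogen-bonded to the ketone, giving ethers that survive steps 4 and 5 and fall to BCl3 in step 6.

Step 4
Reactants: 5 1-[2,4,6-tris(benzyloxy)phenyl]ethan-1-one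
Product: 7 3-acetyl-2,4,6-tris(benzyloxy)benzaldehyde, via iminium salt 6 (not isolated)
Conditions: POCl3 (1.5 equiv), DMF, 0 °C → 40 °C; then H2O, rt
Reagents that add atoms: N,N-dimethylformamide, CN(C)C=O (formyl carbon, and the NMe2 group of 6); phosphoryl chloride, O=P(Cl)(Cl)Cl (counter-ion of 6 only); water, O (aldehyde oxygen)
Why: Vilsmeier–Haack formylation at one of the two equivalent ring positions activated by all three benzyloxy groups and only meta to the twisted acetyl group; monoformylation is self-limiting, the di-ortho-substituted methyl ketone enolises too slowly at 40 °C to react, and water hydrolyses 6 to the aldehyde.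

Step 5
Reactants: 7 3-acetyl-2,4,6-tris(benzyloxy)benzaldehyde; 3 1-(3-bromo-2,4,6-trimethoxy-5-methylphenyl)ethan-1-one
Product: 9 1-[3-[(3-acetyl-2,4,6-trimethoxy-5-methylphenyl)methyl]-2,4,6-tris(benzyloxy)phenyl]ethan-1-one, via hydrazone 8 (not isolated)
Conditions: 7 (1.3 equiv), N2H4·H2O (1.5 equiv), THF, rt, then volatiles removed; 3 (1.0 equiv), Ni(cod)2 (10 mol %), PMe3 (20 mol %), K3PO4 (2 equiv), THF, 70 °C
Reagents that add atoms: hydrazine (used as the hydrate), NN (its nitrogen atoms are carried only by intermediate 8 and leave as N2 on the way to 9)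
Why: Proposed new method: the N–H hydrazone 8 serves as a traceless benzyl-carbanion equivalent of aldehyde 7, so zerovalent nickel inserts into the C–Br bond of 3, the hydrazone binds the resulting aryl–nickel bromide (divalent nickel), K3PO4 removes the N–H proton, loss of N2 leaves an aryl(benzyl)nickel species and reductive elimination joins two carbons that are both electrophilic in 7 and 3; the closest known reaction type is the nickel-catalysed cross-coupling of aldehyde N–H hydrazones with aryl halides (a Wolff–Kishner-type carbanion coupling), here stretched to partners with two ortho alkoxy groups on each side and two hindered aryl methyl ketones that do not condense with hydrazine, and no stereocentre is formed.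

Step 6
Reactants: 9 1-[3-[(3-acetyl-2,4,6-trimethoxy-5-methylphenyl)methyl]-2,4,6-tris(benzyloxy)phenyl]ethan-1-one
Product: 10 1-[3-[(3-acetyl-2,4-dihydroxy-6-methoxy-5-methylphenyl)methyl]-2,4,6-trihydroxyphenyl]ethan-1-one
Conditions: BCl3 (8 equiv), C6HMe5 (6 equiv), CH2Cl2, −78 °C → rt; then H2O
Reagents that add atoms: none
Why: Lewis-acid ether cleavage in which BCl3 removes the aryl benzyl ethers at low temperature (pentamethylbenzene traps the benzyl cations so the free ring B carbon is not benzylated) and, on warming, demethylates only the two methoxy groups that chelate boron together with the ortho acetyl carbonyl of ring A, leaving the non-chelating methoxy para to that acetyl in place.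

Step 7
Reactants: 10 1-[3-[(3-acetyl-2,4-dihydroxy-6-methoxy-5-methylphenyl)methyl]-2,4,6-trihydroxyphenyl]ethan-1-one
Product: 11 mallotojaponin, 1-[3-[(3-acetyl-2,4-dihydroxy-6-methoxy-5-methylphenyl)methyl]-2,4,6-trihydroxy-5-(3-methylbut-2-en-1-yl)phenyl]ethan-1-one
Conditions: prenyl bromide (1.1 equiv), 10 % aq KOH, 0 °C; then dilute HCl
Reagents that add atoms: prenyl bromide (1-bromo-3-methylbut-2-ene), CC(C)=CCBr
Why: base-mediated nuclear C-prenylation of an acylphloroglucinol, in which the hydrated polyphenoxide reacts at carbon and the only unsubstituted ring carbon of the molecule (ring B, between two phenoxide oxygens) is alkylated; ring A has no free position and no stereocentre is formed.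

**Compound list**

1 | 2,4,6-trimethoxytoluene (1,3,5-trimethoxy-2-methylbenzene) | COc1cc(OC)c(C)c(OC)c1 | starting material
2 | 1-(2,4,6-trimethoxy-3-methylphenyl)ethan-1-one | CC(=O)c1c(OC)cc(OC)c(C)c1OC | intermediate
3 | 1-(3-bromo-2,4,6-trimethoxy-5-methylphenyl)ethan-1-one | CC(=O)c1c(OC)c(Br)c(OC)c(C)c1OC | intermediate
4 | 1-(2,4,6-trihydroxyphenyl)ethan-1-one (phloroacetophenone) | CC(=O)c1c(O)cc(O)cc1O | starting material
5 | 1-[2,4,6-tris(benzyloxy)phenyl]ethan-1-one | CC(=O)c1c(OCc2ccccc2)cc(OCc2ccccc2)cc1OCc1ccccc1 | intermediate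
6 | [3-acetyl-2,4,6-tris(benzyloxy)phenyl]methylidene-dimethyliminium dichlorophosphate (formed in the flask) | C[N+](C)=Cc1c(OCc2ccccc2)cc(OCc2ccccc2)c(C(C)=O)c1OCc1ccccc1.[O-]P(=O)(Cl)Cl | intermediate
7 | 3-acetyl-2,4,6-tris(benzyloxy)benzaldehyde | O=Cc1c(OCc2ccccc2)cc(OCc2ccccc2)c(C(C)=O)c1OCc1ccccc1 | intermediate
8 | 1-[2,4,6-tris(benzyloxy)-3-[(E)-hydrazinylidenemethyl]phenyl]ethan-1-one (N–H hydrazone of 7, formed in the flask) | N/N=C/c1c(OCc2ccccc2)cc(OCc2ccccc2)c(C(C)=O)c1OCc1ccccc1 | intermediate
9 | 1-[3-[(3-acetyl-2,4,6-trimethoxy-5-methylphenyl)methyl]-2,4,6-tris(benzyloxy)phenyl]ethan-1-one | CC(=O)c1c(OCc2ccccc2)cc(OCc2ccccc2)c(Cc2c(OC)c(C)c(OC)c(C(C)=O)c2OC)c1OCc1ccccc1 | intermediate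
10 | 1-[3-[(3-acetyl-2,4-dihydroxy-6-methoxy-5-methylphenyl)methyl]-2,4,6-trihydroxyphenyl]ethan-1-one | COc1c(C)c(O)c(C(C)=O)c(O)c1Cc1c(O)cc(O)c(C(C)=O)c1O | intermediate
11 | mallotojaponin | COc1c(C)c(O)c(C(C)=O)c(O)c1Cc1c(O)c(CC=C(C)C)c(O)c(C(C)=O)c1O | target

**Totals**

Total step count: 7. Longest linear sequence: 5 steps (steps 3, 4, 5, 6, 7 from 4; equally steps 1, 2, 5, 6, 7 from 1).

**Steps most likely to fail**

Step 5 is the riskiest. Both partners carry two ortho alkoxy groups, so oxidative addition and the final reductive elimination are slow. Simple Wolff–Kishner reduction of 8 to the methylarene, hydrodebromination of 3 and N-arylation of the hydrazone can compete. Fallback, with the same polarity pattern but a preformed organometallic: setting out from 7, NaBH4 (MeOH–THF, 0 °C) reduces only the aldehyde to the benzylic alcohol 1-[2,4,6-tris(benzyloxy)-3-(hydroxymethyl)phenyl]ethan-1-one F1. SOCl2 (CH2Cl2, 0 °C) converts it to the labile chloride 1-[2,4,6-tris(benzyloxy)-3-(chloromethyl)phenyl]ethan-1-one F2, which is used crude. Zinc dust with LiCl in THF inserts to give [3-acetyl-2,4,6-tris(benzyloxy)benzyl]zinc chloride F3. A Negishi coupling of this benzylzinc reagent with 3 (Pd(OAc)2, SPhos, THF, 50 °C) comes back to the route at 9.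

Step 7 is the next risk. Five free phenols invite O-prenylation and dearomatising double alkylation, and yields of such nuclear prenylations are typically modest. Fallback, replacing the alkylation by a cross-coupling: setting out from 10, NIS (1.0 equiv, MeCN, 0 °C) iodinates the only free ring carbon to give 1-[3-[(3-acetyl-2,4-dihydroxy-6-methoxy-5-methylphenyl)methyl]-2,4,6-trihydroxy-5-iodophenyl]ethan-1-one F4. A Suzuki–Miyaura coupling with prenylboronic acid pinacol ester (Pd(OAc)2, a bulky biarylphosphine chosen for linear selectivity, K3PO4, THF–H2O, 40 °C) then replaces iodine by the prenyl group and comes back to the route at 11.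

Step 6 is the third risk. The second ortho demethylation may stall, the hindered para methoxy group may be lost on forcing, and the electron-rich diarylmethane may fragment under the Lewis acid. Fallback, moving the selective demethylation to the monomer and finishing by hydrogenolysis:
- Setting out from 2, BCl3 (CH2Cl2, 0 °C → rt) gives 1-(2,6-dihydroxy-4-methoxy-3-methylphenyl)ethan-1-one F5.
- BnBr, K2CO3 in DMF gives 1-[2,6-bis(benzyloxy)-4-methoxy-3-methylphenyl]ethan-1-one F6.
- NBS in MeCN gives 1-[2,6-bis(benzyloxy)-3-bromo-4-methoxy-5-methylphenyl]ethan-1-one F7.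
- Coupling of F7 with hydrazone 8 under the conditions of step 5 gives 1-[3-[[3-acetyl-2,4-bis(benzyloxy)-6-methoxy-5-methylphenyl]methyl]-2,4,6-tris(benzyloxy)phenyl]ethan-1-one F8.
- H2 over Pd/C (EtOAc–MeOH, rt) removes all five benzyl groups and comes back to the route at 10.

**Further compounds**

F1 | step 5 | 1-[2,4,6-tris(benzyloxy)-3-(hydroxymethyl)phenyl]ethan-1-one | CC(=O)c1c(OCc2ccccc2)cc(OCc2ccccc2)c(CO)c1OCc1ccccc1
F2 | step 5 | 1-[2,4,6-tris(benzyloxy)-3-(chloromethyl)phenyl]ethan-1-one | CC(=O)c1c(OCc2ccccc2)cc(OCc2ccccc2)c(CCl)c1OCc1ccccc1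
F3 | step 5 | [3-acetyl-2,4,6-tris(benzyloxy)benzyl]zinc chloride | CC(=O)c1c(OCc2ccccc2)cc(OCc2ccccc2)c(C[Zn]Cl)c1OCc1ccccc1
F4 | step 7 | 1-[3-[(3-acetyl-2,4-dihydroxy-6-methoxy-5-methylphenyl)methyl]-2,4,6-trihydroxy-5-iodophenyl]ethan-1-one | COc1c(C)c(O)c(C(C)=O)c(O)c1Cc1c(O)c(I)c(O)c(C(C)=O)c1O
F5 | step 6 | 1-(2,6-dihydroxy-4-methoxy-3-methylphenyl)ethan-1-one | CC(=O)c1c(O)cc(OC)c(C)c1O
F6 | step 6 | 1-[2,6-bis(benzyloxy)-4-methoxy-3-methylphenyl]ethan-1-one | CC(=O)c1c(OCc2ccccc2)cc(OC)c(C)c1OCc1ccccc1
F7 | step 6 | 1-[2,6-bis(benzyloxy)-3-bromo-4-methoxy-5-methylphenyl]ethan-1-one | CC(=O)c1c(OCc2ccccc2)c(Br)c(OC)c(C)c1OCc1ccccc1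
F8 | step 6 | 1-[3-[[3-acetyl-2,4-bis(benzyloxy)-6-methoxy-5-methylphenyl]methyl]-2,4,6-tris(benzyloxy)phenyl]ethan-1-one | CC(=O)c1c(OCc2ccccc2)cc(OCc2ccccc2)c(Cc2c(OC)c(C)c(OCc3ccccc3)c(C(C)=O)c2OCc2ccccc2)c1OCc1ccccc1
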